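(The constants used here come from no measurement, and the outcome is calculated.)

The ratio of [target] to the sum of what is dissolved is the quantity I carry through this flask. Solid substrate dissolves into starting material, which passes reversibly into target; target passes reversibly into its isomer, and the isomer reversibly back into starting material.

solid substrate 24 mM; time 80 min

    starting material ⇌ target (K1 = 1.8, k1 = 3.5 × 10⁻⁴ /s)
    solid substrate ⇌ starting material, rate k2*(cs2 - [starting material]) while solid is left; crystals form when [starting material] > cs2 (cs2 = 16 mM, k2 = 1.3 × 10⁻⁴ /s)
    target ⇌ isomer of the product (K3 = 1.1, k3 = 2.7 × 10⁻⁴ /s)
    isomer of the product ⇌ starting material (k4 = 6.6 × 10⁻⁵ /s)

- amount of target at 80 min, in percent of the solid substrate charged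
- concentration of starting material in solution at 80 min, in percent of saturation

I call the first of these y and the second sat.

I build the flask up one process at a time. With dissolving alone, into a solution kept empty, the solid delivers at most 41.6 % of its charge by 80 min. That is less than the charge, so in this reckoning solid stands beside the solution to the end, and if target took that whole amount, y would have this value. Now I add the passing into target, with equilibrium constant 1.8: at rest, target holds 64.3 % of the solution, so y falls to 26.7 %. Then I add the isomer, with constant 1.1 against target, and close the cycle. The ratio [target]/([starting material]+[target]+[isomer of the product]) at rest becomes 37.7 %, the resting share of target, which is the thermodynamic limit of the solution. The zero of this scale is the symmetric case: constants of 1 give each form 33.3 %, and target stands a little above that. This brings y to 15.7 %. But the flask is not at rest. The relaxation half-life between starting material and target is 21.2 min, shorter than the run of 80 min, so target follows the feed, though with a lag of that half-life over ln(2), 30.6 min. Taking that lag off the run gives y = 9.67 %, the figure I commit to. For sat I have no reckoning of my own.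

The forecast gives y = 10.8 % and sat = 24 %, holding that “The solution species relax among themselves much faster than that feed”. Its y stands above mine.

The simulation gives y = 10.8 % and sat = 24.2 %, so the forecast holds within its margin. To move y by 5 points, the time of reading has to go to 48.7 min or 113 min.

In this flask at 80.0 min, starting material is still made 1.28 times as fast as it is used up, each step taken net, and target holds 30.9 % of what has dissolved, below the resting share of 37.7 %. The same flask read at 5.0 h has 0 % of its charge left as solid, and target, at 37.6 % of the charge, holds 37.6 % of what has dissolved.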